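## Plan

1. Retrosynthesis: the dihydropyran is opened at O1–C6 (dehydrogenative etherification of an alkenol). The benzofuran is then taken apart at its furan O–C2 and C3–C3a bonds (o-iodophenol plus terminal 1,3-enyne). The chain is cut at C2–C3 (aldol) and at the enyne C(sp2)–C(sp) bond (ethynylation of a 2-bromoallyl unit).
2. Forward: the chain is assembled on an oxazolidinone (acylation, ethynylation, aldol), reduced and acetylated. The benzofuran ring is closed first by Sonogashira coupling–cycloisomerisation with an iodohydroquinone ketone, the dihydropyran ring is closed last, and two deprotections follow.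
3. Stereochemistry: C2 (R) and C3 (S) arise together in one Evans syn-aldol reaction directed by (R)-4-benzyloxazolidin-2-one. The syn pair becomes the trans 2,3-relationship of the ring and no later step touches it.
4. Enabling feature: in the dihydropyran (O1, C2 aryl, C3 acetoxymethyl, C4H2, C5 benzofuran-2-yl, C6H) the enol ether C5=C6 is also the 1,1-disubstituted alkene of a 2-alkenylbenzofuran, and O1 is the oxygen of a hydroxyl group on C2. O1–C6 can therefore be made by adding that alcohol to the terminus of the alkene radical cation and restoring the double bond with loss of H2.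

Key step: step 10

Remark: 4-bromopent-4-enoic acid is taken as a catalogue compound (it is otherwise reached from diethyl malonate and 2,3-dibromopropene); the locants O1 and C2–C6 are those of the dihydropyran ring of the target throughout.

## Route

Step 1
Reactants: 1 (R)-4-benzyloxazolidin-2-one; 2 4-bromopent-4-enoic acid
Product: 4 (R)-4-benzyl-3-(4-bromopent-4-enoyl)oxazolidin-2-one, via mixed pivalic anhydride 3 (not isolated)
Conditions: 2, PivCl, Et3N, THF, −20 °C; then LiCl, 1, −20 °C to rt
Reagents that add atoms: none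
Why: N-acylation of the oxazolidinone through the mixed pivalic anhydride with LiCl activation is a standard mild entry to Evans imides and leaves the alkenyl bromide untouched.

Step 2
Reactants: 4 (R)-4-benzyl-3-(4-bromopent-4-enoyl)oxazolidin-2-one
Product: 5 (R)-4-benzyl-3-(4-methylidenehex-5-ynoyl)oxazolidin-2-one
Conditions: HC≡CMgBr, ZnBr2, THF, 0 °C; then 4, Pd(PPh3)4 (5 mol %), rt
Reagents that add atoms: ethynylmagnesium bromide, C#C[Mg]Br
Why: Negishi coupling of the alkenyl bromide with ethynylzinc bromide (formed from the Grignard reagent and ZnBr2 before the imide is added) should give the terminal 1,3-enyne directly, the zinc reagent being too weak a nucleophile to attack the imide.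

Step 3
Reactants: 5 (R)-4-benzyl-3-(4-methylidenehex-5-ynoyl)oxazolidin-2-one; 6 4-formyl-2-methoxyphenyl acetate (vanillin acetate)
Product: 9 (R)-4-benzyl-3-[(2R)-2-[(R)-(4-acetoxy-3-methoxyphenyl)(hydroxy)methyl]-4-methylidenehex-5-ynoyl]oxazolidin-2-one, via dibutylboron Z-enolate 7 (not isolated), via dibutylboron aldolate 8 (not isolated)
Conditions: Bu2BOTf, iPr2NEt, CH2Cl2, 0 °C; 6, −78 to 0 °C; pH 7 buffer, MeOH (no peroxide)
Reagents that add atoms: none
Why: Evans syn-aldol reaction, in which the Z-boron enolate reacts through a closed chair (Zimmerman–Traxler) transition state on the face away from the benzyl group of the (R)-auxiliary, so that the carbinol centre (R) and the α-centre (R as the imide, S after reduction) are set together in the syn relationship that later becomes trans across the ring.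

Step 4
Reactants: 9 (R)-4-benzyl-3-[(2R)-2-[(R)-(4-acetoxy-3-methoxyphenyl)(hydroxy)methyl]-4-methylidenehex-5-ynoyl]oxazolidin-2-one
Product: 10 (1R,2S)-1-(4-hydroxy-3-methoxyphenyl)-2-(2-methylidenebut-3-yn-1-yl)propane-1,3-diol
Conditions: LiBH4, MeOH, THF, 0 °C to rt
Reagents that add atoms: none
Why: Reductive cleavage of the imide with LiBH4 should give the primary alcohol without epimerisation and at the same time reduce off the aryl acetate, which has served only to mask the phenol during the aldol step, so that phenol and primary hydroxyl can be acetylated together next.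

Step 5
Reactants: 10 (1R,2S)-1-(4-hydroxy-3-methoxyphenyl)-2-(2-methylidenebut-3-yn-1-yl)propane-1,3-diol
Product: 11 (2S,3R)-3-(4-acetoxy-3-methoxyphenyl)-3-hydroxy-2-(2-methylidenebut-3-yn-1-yl)propyl acetate
Conditions: AcCl (2.1 equiv), 2,4,6-collidine, CH2Cl2, −78 to 0 °C
Reagents that add atoms: acetyl chloride, CC(=O)Cl
Why: Chemoselective acylation, in which acetyl chloride with a hindered pyridine base at low temperature acylates the primary hydroxyl and the phenol far faster than the secondary benzylic hydroxyl that sits next to a branched carbon.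

Step 6
Reactants: 12 1-(2,5-dimethoxyphenyl)ethanone
Product: 13 1-(4-iodo-2,5-dimethoxyphenyl)ethanone
Conditions: I2, AgO2CCF3, CHCl3, rt
Reagents that add atoms: iodine, II
Why: Electrophilic aromatic iodination with iodine and silver trifluoroacetate, which by analogy with the halogenation of 2,5-dimethoxybenzaldehyde should occur at C4, ortho to the C5 methoxy group and para to the acetyl group.

Step 7
Reactants: 13 1-(4-iodo-2,5-dimethoxyphenyl)ethanone
Product: 15 1-(2,5-dihydroxy-4-iodophenyl)ethanone, via bis(dibromoboryl) aryl ether 14 (not isolated)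
Conditions: BBr3, CH2Cl2, −78 °C to rt; H2O
Reagents that add atoms: none
Why: Lewis-acid cleavage of aryl methyl ethers with BBr3 removes both methyl groups through the aryl borate and leaves the aryl iodide and the ketone intact.

Step 8
Reactants: 11 (2S,3R)-3-(4-acetoxy-3-methoxyphenyl)-3-hydroxy-2-(2-methylidenebut-3-yn-1-yl)propyl acetate; 15 1-(2,5-dihydroxy-4-iodophenyl)ethanone
Product: 17 (2S,3R)-3-(4-acetoxy-3-methoxyphenyl)-2-[2-(6-acetyl-5-hydroxy-1-benzofuran-2-yl)prop-2-en-1-yl]-3-hydroxypropyl acetate, via o-alkynylphenol 16 (not isolated)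
Conditions: PdCl2(PPh3)2 (3 mol %), CuI (5 mol %), Et3N, DMF, rt then 50 °C, Ar
Reagents that add atoms: none
Why: Sonogashira coupling of the aryl iodide with the terminal enyne, followed in the same flask by 5-endo-dig cycloisomerisation of the o-alkynylphenol (the alkyne is activated by the para acetyl group), is the classical way to 2-(alk-1-en-2-yl)benzofurans, and only the hydroxyl ortho to the alkyne can close, which fixes the position of the ring oxygen.

Step 9
Reactants: 17 (2S,3R)-3-(4-acetoxy-3-methoxyphenyl)-2-[2-(6-acetyl-5-hydroxy-1-benzofuran-2-yl)prop-2-en-1-yl]-3-hydroxypropyl acetate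
Product: 18 (2S,3R)-3-(4-acetoxy-3-methoxyphenyl)-2-[2-[6-acetyl-5-(tert-butyldimethylsilyloxy)-1-benzofuran-2-yl]prop-2-en-1-yl]-3-hydroxypropyl acetate
Conditions: TBSCl, Et3N, DMF, 0 °C to rt
Reagents that add atoms: tert-butyldimethylsilyl chloride, CC(C)(C)[Si](C)(C)Cl
Why: Phenol-selective silylation, since the acidic phenol reacts with the silyl chloride and a tertiary amine whereas a hindered secondary aldol-type hydroxyl needs a silyl triflate, and the non-nucleophilic base avoids acyl transfer from the aryl acetate.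

Step 10
Reactants: 18 (2S,3R)-3-(4-acetoxy-3-methoxyphenyl)-2-[2-[6-acetyl-5-(tert-butyldimethylsilyloxy)-1-benzofuran-2-yl]prop-2-en-1-yl]-3-hydroxypropyl acetate
Product: 19 [(2R,3S)-2-(4-acetoxy-3-methoxyphenyl)-5-[6-acetyl-5-(tert-butyldimethylsilyloxy)-1-benzofuran-2-yl]-3,4-dihydro-2H-pyran-3-yl]methyl acetate
Conditions: 3,6-di-tert-butyl-9-mesityl-10-phenylacridinium tetrafluoroborate (5 mol %), Co(dmgH)2(py)Cl (5 mol %), degassed MeCN (0.02 M), 450 nm LEDs, rt, Ar
Reagents that add atoms: none
Why: Proposed new method: the excited acridinium should oxidise the 2-alkenylbenzofuran of 18 to its radical cation, the C2 hydroxyl then adds to the terminal carbon C6, proton loss leaves a tertiary radical at C5 delocalised into the benzofuran, and the cobaloxime in its divalent state takes the hydrogen atom from C6 to give the C5=C6 enol ether, after which the cobalt hydride and the proton release H2 and the reduced acridine radical returns trivalent cobalt to the divalent state. The closest known reaction types are the intermolecular acridinium/cobaloxime dehydrogenative anti-Markovnikov alkoxylation of 1,1-disubstituted aryl alkenes to enol ethers and the acridinium-catalysed intramolecular anti-Markovnikov hydroetherification of alkenols, and this step combines the two. The dihydropyran closes in the 6-endo-trig mode, because attack at C6 gives the stabilised tertiary radical while attack at C5 in the 5-exo sense would generate an unstabilised primary radical. No stereocentre is created, and C2 and C3 pass through unchanged in the neutral, oxidant-free medium. Two selectivities are needed: oxidation at the alkene and not at the guaiacyl ring, which the aryl acetate on that ring and the silyloxy donor on the benzofuran should secure, and loss of hydrogen from C6 and not from C4, which is favoured because the C6–H bond is weakened by the adjacent oxygen and its removal gives an enol ether conjugated with the benzofuran.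

Step 11
Reactants: 19 [(2R,3S)-2-(4-acetoxy-3-methoxyphenyl)-5-[6-acetyl-5-(tert-butyldimethylsilyloxy)-1-benzofuran-2-yl]-3,4-dihydro-2H-pyran-3-yl]methyl acetate
Product: 20 [(2R,3S)-2-(4-acetoxy-3-methoxyphenyl)-5-(6-acetyl-5-hydroxy-1-benzofuran-2-yl)-3,4-dihydro-2H-pyran-3-yl]methyl acetate
Conditions: Bu4NF, AcOH (1:1), THF, 0 °C
Reagents that add atoms: none
Why: Fluoride cleavage of an aryl silyl ether is fast at 0 °C, and buffering with acetic acid keeps the medium from becoming basic enough to cleave or shift the acetates or acidic enough to harm the enol ether.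

Step 12
Reactants: 20 [(2R,3S)-2-(4-acetoxy-3-methoxyphenyl)-5-(6-acetyl-5-hydroxy-1-benzofuran-2-yl)-3,4-dihydro-2H-pyran-3-yl]methyl acetate
Product: 21 propolis-benzofuran A, [(2R,3S)-5-(6-acetyl-5-hydroxy-1-benzofuran-2-yl)-2-(4-hydroxy-3-methoxyphenyl)-3,4-dihydro-2H-pyran-3-yl]methyl acetate
Conditions: NH4OAc, MeOH–H2O (4:1), rt
Reagents that add atoms: none
Why: Ammonium acetate in aqueous methanol is a neutral transesterification medium known to remove phenolic acetates while leaving alkyl acetates alone, and the near-neutral pH should spare the cyclic enol ether.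

## Compound list

1 | (R)-4-benzyloxazolidin-2-one | O=C1N[C@H](Cc2ccccc2)CO1 | starting material
2 | 4-bromopent-4-enoic acid | OC(=O)CCC(Br)=C | starting material
3 | 4-bromopent-4-enoic pivalic anhydride | C=C(Br)CCC(=O)OC(=O)C(C)(C)C | intermediate
4 | (R)-4-benzyl-3-(4-bromopent-4-enoyl)oxazolidin-2-one | O=C1OC[C@@H](Cc2ccccc2)N1C(=O)CCC(Br)=C | intermediate
5 | (R)-4-benzyl-3-(4-methylidenehex-5-ynoyl)oxazolidin-2-one | O=C1OC[C@@H](Cc2ccccc2)N1C(=O)CCC(=C)C#C | intermediate
6 | 4-formyl-2-methoxyphenyl acetate (vanillin acetate) | COc1cc(C=O)ccc1OC(C)=O | starting material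
7 | dibutylboron Z-enolate of 5 | CCCCB(CCCC)O/C(=C\CC(=C)C#C)N1C(=O)OC[C@H]1Cc1ccccc1 | intermediate
8 | dibutylboron aldolate of 9 | COc1cc([C@H](OB(CCCC)CCCC)[C@H](C(=O)N2C(=O)OC[C@H]2Cc2ccccc2)CC(=C)C#C)ccc1OC(C)=O | intermediate
9 | (R)-4-benzyl-3-[(2R)-2-[(R)-(4-acetoxy-3-methoxyphenyl)(hydroxy)methyl]-4-methylidenehex-5-ynoyl]oxazolidin-2-one | COc1cc([C@H](O)[C@H](C(=O)N2C(=O)OC[C@H]2Cc2ccccc2)CC(=C)C#C)ccc1OC(C)=O | intermediate
10 | (1R,2S)-1-(4-hydroxy-3-methoxyphenyl)-2-(2-methylidenebut-3-yn-1-yl)propane-1,3-diol | COc1cc([C@H](O)[C@H](CO)CC(=C)C#C)ccc1O | intermediate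
11 | (2S,3R)-3-(4-acetoxy-3-methoxyphenyl)-3-hydroxy-2-(2-methylidenebut-3-yn-1-yl)propyl acetate | COc1cc([C@H](O)[C@H](COC(C)=O)CC(=C)C#C)ccc1OC(C)=O | intermediate
12 | 1-(2,5-dimethoxyphenyl)ethanone | COc1ccc(OC)c(C(C)=O)c1 | starting material
13 | 1-(4-iodo-2,5-dimethoxyphenyl)ethanone | COc1cc(C(C)=O)c(OC)cc1I | intermediate
14 | 1-[2,5-bis(dibromoboryloxy)-4-iodophenyl]ethanone | CC(=O)c1cc(OB(Br)Br)c(I)cc1OB(Br)Br | intermediate
15 | 1-(2,5-dihydroxy-4-iodophenyl)ethanone | CC(=O)c1cc(O)c(I)cc1O | intermediate
16 | (2S,3R)-3-(4-acetoxy-3-methoxyphenyl)-2-[4-(4-acetyl-2,5-dihydroxyphenyl)-2-methylidenebut-3-yn-1-yl]-3-hydroxypropyl acetate | COc1cc([C@H](O)[C@H](COC(C)=O)CC(=C)C#Cc2cc(O)c(C(C)=O)cc2O)ccc1OC(C)=O | intermediate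
17 | (2S,3R)-3-(4-acetoxy-3-methoxyphenyl)-2-[2-(6-acetyl-5-hydroxy-1-benzofuran-2-yl)prop-2-en-1-yl]-3-hydroxypropyl acetate | COc1cc([C@H](O)[C@H](COC(C)=O)CC(=C)c2cc3cc(O)c(C(C)=O)cc3o2)ccc1OC(C)=O | intermediate
18 | (2S,3R)-3-(4-acetoxy-3-methoxyphenyl)-2-[2-[6-acetyl-5-(tert-butyldimethylsilyloxy)-1-benzofuran-2-yl]prop-2-en-1-yl]-3-hydroxypropyl acetate | COc1cc([C@H](O)[C@H](COC(C)=O)CC(=C)c2cc3cc(O[Si](C)(C)C(C)(C)C)c(C(C)=O)cc3o2)ccc1OC(C)=O | intermediate
19 | [(2R,3S)-2-(4-acetoxy-3-methoxyphenyl)-5-[6-acetyl-5-(tert-butyldimethylsilyloxy)-1-benzofuran-2-yl]-3,4-dihydro-2H-pyran-3-yl]methyl acetate | COc1cc([C@@H]2OC=C(c3cc4cc(O[Si](C)(C)C(C)(C)C)c(C(C)=O)cc4o3)C[C@H]2COC(C)=O)ccc1OC(C)=O | intermediate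
20 | [(2R,3S)-2-(4-acetoxy-3-methoxyphenyl)-5-(6-acetyl-5-hydroxy-1-benzofuran-2-yl)-3,4-dihydro-2H-pyran-3-yl]methyl acetate | COc1cc([C@@H]2OC=C(c3cc4cc(O)c(C(C)=O)cc4o3)C[C@H]2COC(C)=O)ccc1OC(C)=O | intermediate
21 | propolis-benzofuran A, [(2R,3S)-5-(6-acetyl-5-hydroxy-1-benzofuran-2-yl)-2-(4-hydroxy-3-methoxyphenyl)-3,4-dihydro-2H-pyran-3-yl]methyl acetate | COc1cc([C@@H]2OC=C(c3cc4cc(O)c(C(C)=O)cc4o3)C[C@H]2COC(C)=O)ccc1O | target

## Step count and risks

Total step count: 12. Longest linear sequence: 10 steps (steps 1–5 and 8–12); steps 6 and 7 prepare the iodophenol.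

**Step 10 (key step).** What may go wrong: hydrogen may be lost from C4 so that the double bond ends up in the allylic position, the electron-rich enol ether may be oxidised further once formed, or the alkene radical cation may dimerise before the hydroxyl traps it. The fallback uses known chemistry and runs from 18 back to 19. The secondary hydroxyl of 18 is vinylated by transfer vinylation with butyl vinyl ether (Pd(O2CCF3)2, 4,7-diphenyl-1,10-phenanthroline, Et3N, 75 °C) to give the O-vinyl ether of 18 F1. Enol ether–olefin ring-closing metathesis of F1 with the second-generation Grubbs catalyst RuCl2(=CHPh)(PCy3)(H2IMes) in toluene at 70 °C would then join C5 to the vinyl ether carbon with loss of ethene. This gives the same ring with O1–C6 and C5=C6 in place, that is 19.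

**Step 8 (coupling–cycloisomerisation).** What may go wrong: the acetyl group of the guaiacyl acetate may be transferred to the free phenols under the amine base, the conjugated enyne may oligomerise, or the sequence may stall at the o-alkynylphenol. The fallback runs from 15 and 11 back to 17 and separates coupling from ring closure. Both phenols of 15 are silylated (TBSCl, imidazole, DMF) to give 1-[2,5-bis(tert-butyldimethylsilyloxy)-4-iodophenyl]ethanone F2. Sonogashira coupling of F2 with 11 (PdCl2(PPh3)2, CuI, Et3N, THF, rt) gives the bis-silylated aryl enyne F3, in which no phenol is free to accept an acetyl group or to cyclise. Buffered fluoride (Bu4NF, AcOH, THF, 0 °C) then liberates 16, which is isolated this time and closed to 17 under neutral conditions by gold-catalysed hydroalkoxylation of the alkyne (Ph3PAuCl, AgOTf, toluene, rt).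

**Step 5 (selective diacetylation).** What may go wrong: acetylation may run on to the secondary hydroxyl or stop after one acetyl group, so that the diacetate is not obtained cleanly. The fallback runs from 9 back to 11 and masks the secondary hydroxyl before the reduction. TESOTf and 2,6-lutidine (CH2Cl2, −78 °C) convert 9 into the triethylsilyl ether of 9 F4. LiBH4 (MeOH, THF, 0 °C) then gives the triethylsilyl-protected phenol alcohol F5. Exhaustive acetylation (Ac2O, pyridine, DMAP) gives the triethylsilyl-protected diacetate F6, and HF·pyridine in THF–pyridine at 0 °C removes the silyl group to give 11.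

## Further compounds

F1 | step 10 | (2S,3R)-3-(4-acetoxy-3-methoxyphenyl)-2-[2-[6-acetyl-5-(tert-butyldimethylsilyloxy)-1-benzofuran-2-yl]prop-2-en-1-yl]-3-(ethenyloxy)propyl acetate | COc1cc([C@H](OC=C)[C@H](COC(C)=O)CC(=C)c2cc3cc(O[Si](C)(C)C(C)(C)C)c(C(C)=O)cc3o2)ccc1OC(C)=O
F2 | step 8 | 1-[2,5-bis(tert-butyldimethylsilyloxy)-4-iodophenyl]ethanone | CC(=O)c1cc(O[Si](C)(C)C(C)(C)C)c(I)cc1O[Si](C)(C)C(C)(C)C
F3 | step 8 | (2S,3R)-3-(4-acetoxy-3-methoxyphenyl)-2-[4-[4-acetyl-2,5-bis(tert-butyldimethylsilyloxy)phenyl]-2-methylidenebut-3-yn-1-yl]-3-hydroxypropyl acetate | COc1cc([C@H](O)[C@H](COC(C)=O)CC(=C)C#Cc2cc(O[Si](C)(C)C(C)(C)C)c(C(C)=O)cc2O[Si](C)(C)C(C)(C)C)ccc1OC(C)=O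
F4 | step 5 | (R)-4-benzyl-3-[(2R)-2-[(R)-(4-acetoxy-3-methoxyphenyl)(triethylsilyloxy)methyl]-4-methylidenehex-5-ynoyl]oxazolidin-2-one | COc1cc([C@H](O[Si](CC)(CC)CC)[C@H](C(=O)N2C(=O)OC[C@H]2Cc2ccccc2)CC(=C)C#C)ccc1OC(C)=O
F5 | step 5 | 4-[(1R,2S)-3-hydroxy-2-(2-methylidenebut-3-yn-1-yl)-1-(triethylsilyloxy)propyl]-2-methoxyphenol | COc1cc([C@H](O[Si](CC)(CC)CC)[C@H](CO)CC(=C)C#C)ccc1O
F6 | step 5 | (2S,3R)-3-(4-acetoxy-3-methoxyphenyl)-2-(2-methylidenebut-3-yn-1-yl)-3-(triethylsilyloxy)propyl acetate | COc1cc([C@H](O[Si](CC)(CC)CC)[C@H](COC(C)=O)CC(=C)C#C)ccc1OC(C)=O
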